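**Retrosynthetic overview**
1. I do not sulfenylate, brominate or lithiate a pre-formed indole. The indole π-system appears only in the last step: cutting the S–CH3 bond of the C2 thioether leads back to thiolactam 8 (aromatising S-methylation).
2. Thiolactam 8 comes from lactam 7 by C=O to C=S exchange.
3. Key disconnection: 7 comes from 3,4,5-tribromoaniline 1 and MeSCH2CO2Et 2 by an azasulfonium-ylide [2,3]-sigmatropic shift (Gassman). This makes C3–C3a and delivers the C3–SMe group in one event, and the sulfur that is normally stripped off afterwards is kept as a target atom.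
4. Ring order: the benzene ring is bought with all three Br in place. Compound 1 is C2v-symmetric, so both ortho C–H positions are equivalent and only one regioisomer can form. The five-membered ring is the only ring made (C3–C3a, then N1–C2, step 1), and it is aromatised in step 3.

Assumption: the target is a flat, achiral indole with no stereogenic element, so "single enantiomer" needs no stereocontrol (the transient C3 centre in 6–8 is racemic and disappears on aromatisation), and 1 and 2 are taken as catalogue chemicals.

**Step 1**
Reactants: 1 3,4,5-tribromoaniline; 2 ethyl 2-(methylsulfanyl)acetate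
Product: 7 (±)-4,5,6-tribromo-3-(methylsulfanyl)-1,3-dihydro-2H-indol-2-one, via N-chloro-3,4,5-tribromoaniline 3 (not isolated), via (2-ethoxy-2-oxoethyl)(methyl)[(3,4,5-tribromophenyl)amino]sulfonium chloride 4 (not isolated), via ethyl {methyl[(3,4,5-tribromophenyl)amino]-λ4-sulfanylidene}acetate (azasulfonium ylide) 5 (not isolated), via ethyl (±)-2-(2-amino-4,5,6-tribromophenyl)-2-(methylsulfanyl)acetate 6 (not isolated)
Conditions: t-BuOCl (1.0 equiv), CH2Cl2, −70 °C, 20 min; 2 (1.1 equiv), −70 °C, 2 h; Et3N (1.2 equiv), −70 °C → rt; then 2 M aq HCl, THF, rt → 45 °C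
Reagents that add atoms: none
Why: Gassman oxindole synthesis, in which t-BuOCl N-chlorinates 1, sulfide 2 displaces chloride at nitrogen to give 4, Et3N forms the ester-stabilised ylide 5, a Sommelet–Hauser-type [2,3]-sigmatropic shift with rearomatisation places the CH(SMe)CO2Et carbon on one of the two equivalent ortho carbons (a concerted step that, unlike a Friedel–Crafts closure, is not slowed by three deactivating Br, suits electron-poor anilines in the N-chloro protocol, and tolerates a substituent next to the reacting carbon), and acid lactamises 6; the new C3 centre is racemic and is erased in step 3.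

**Step 2**
Reactants: 7 (±)-4,5,6-tribromo-3-(methylsulfanyl)-1,3-dihydro-2H-indol-2-one
Product: 8 (±)-4,5,6-tribromo-3-(methylsulfanyl)-1,3-dihydro-2H-indole-2-thione (in equilibrium with its 2-sulfanylindole tautomer)
Conditions: Lawesson's reagent (0.55 equiv), degassed toluene, 90 °C, 2 h, Ar
Reagents that add atoms: Lawesson's reagent, COc1ccc(cc1)P1(=S)SP(=S)(S1)c1ccc(OC)cc1
Why: Lawesson thionation (Wittig-like [2+2]/cycloreversion of the dithiophosphine ylide on the lactam C=O) acts on the only carbonyl group, leaves C–Br, thioether and N–H untouched, and is standard for oxindole to indoline-2-thione, while excluding air keeps the thiol tautomer from oxidising to the disulfide.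

**Step 3**
Reactants: 8 (±)-4,5,6-tribromo-3-(methylsulfanyl)-1,3-dihydro-2H-indole-2-thione
Product: 9 4,5,6-tribromo-2,3-bis(methylsulfanyl)-1H-indole
Conditions: MeI (1.05 equiv), K2CO3 (1.1 equiv), degassed acetone, 0 °C → rt, 1 h
Reagents that add atoms: iodomethane, CI
Why: Thioamide S-alkylation (SN2), in which the soft indole-2-thiolate formed from the acidic thiolactam attacks MeI through sulfur rather than C3 or N, and the resulting cyclic thioimidate exists as the aromatic 1H-indole, which removes the C3 stereocentre and gives the achiral target.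

**Compound list**
1 | 3,4,5-tribromoaniline | Nc1cc(Br)c(Br)c(Br)c1 | starting material
2 | ethyl 2-(methylsulfanyl)acetate | CCOC(=O)CSC | starting material
3 | N-chloro-3,4,5-tribromoaniline | ClNc1cc(Br)c(Br)c(Br)c1 | intermediate
4 | (2-ethoxy-2-oxoethyl)(methyl)[(3,4,5-tribromophenyl)amino]sulfonium chloride (racemic) | CCOC(=O)C[S+](C)Nc1cc(Br)c(Br)c(Br)c1.[Cl-] | intermediate
5 | ethyl {methyl[(3,4,5-tribromophenyl)amino]-λ4-sulfanylidene}acetate (azasulfonium ylide, racemic) | CCOC(=O)[CH-][S+](C)Nc1cc(Br)c(Br)c(Br)c1 | intermediate
6 | ethyl (±)-2-(2-amino-4,5,6-tribromophenyl)-2-(methylsulfanyl)acetate | CCOC(=O)C(SC)c1c(N)cc(Br)c(Br)c1Br | intermediate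
7 | (±)-4,5,6-tribromo-3-(methylsulfanyl)-1,3-dihydro-2H-indol-2-one | CSC1C(=O)Nc2cc(Br)c(Br)c(Br)c12 | intermediate
8 | (±)-4,5,6-tribromo-3-(methylsulfanyl)-1,3-dihydro-2H-indole-2-thione | CSC1C(=S)Nc2cc(Br)c(Br)c(Br)c12 | intermediate
9 | 4,5,6-tribromo-2,3-bis(methylsulfanyl)-1H-indole | CSc1[nH]c2cc(Br)c(Br)c(Br)c2c1SC | target

Total step count: 3. Longest linear sequence: 3.

**Steps most likely to fail, with fallbacks**

Step 1 carries the highest risk. Compound 1 is weakly basic and poorly soluble at −70 °C. The [2,3]-shift must enter a C–H flanked by Br, and ring chlorination can compete. The fallback sets out from 1 and 2 and returns at 7. It replaces the sigmatropic C–C bond formation by a Pummerer/Friedel–Crafts closure from the N-acylated aniline. AlMe3-mediated aminolysis of 2 by 1 (toluene, 80 °C) gives 2-(methylsulfanyl)-N-(3,4,5-tribromophenyl)acetamide F1. NaIO4 (aq MeOH/THF, 0 °C → rt) oxidises it to (±)-2-(methanesulfinyl)-N-(3,4,5-tribromophenyl)acetamide F2. TFAA followed by BF3·OEt2 (CH2Cl2, 0 °C → reflux) then triggers a Pummerer cyclisation. The closure occurs at the ring carbon that is ortho to the amide nitrogen, ortho to one Br and para to another, so all of these groups direct to that carbon, and the product is 7.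

Step 2 carries the second risk. Compound 8 may oxidise or dimerise, or lose MeSH at 90 °C. The fallback sets out from 7 and returns at 9, skipping 8. It removes the lactam oxygen instead of exchanging it. BH3·THF (0 °C → rt, acidic work-up) reduces 7 with dehydration to 4,5,6-tribromo-3-(methylsulfanyl)-1H-indole F3. Dimethyl(methylsulfanyl)sulfonium tetrafluoroborate (CH2Cl2, 0 °C → rt) then transfers MeS+ to C3, and one sulfur migrates to C2 (ipso attack and 1,2-shift, the established course of the second sulfenylation of 3-sulfenylindoles) to give 9.

Step 3 carries the third risk. A disulfide may form before alkylation, and the ambident anion may be alkylated at C3 or over-alkylated. The fallback sets out from 8 and returns at 9. It reverses the polarity of the S–CH3 bond formation. I2 (0.5 equiv, EtOH, rt) deliberately converts 8 into the air-stable bis[4,5,6-tribromo-3-(methylsulfanyl)-1H-indol-2-yl] disulfide F4, which is purified by crystallisation. MeMgBr (THF, −20 → 0 °C; two equivalents are consumed by the N–H groups and one by S–S) then attacks the electrophilic sulfur, far faster than any Br/Mg exchange. This gives 9 without any alkylating agent meeting the anion. The thiolate half is recovered as 8 on work-up and re-oxidised to F4.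

**Further compounds**
F1 | step 1 | 2-(methylsulfanyl)-N-(3,4,5-tribromophenyl)acetamide | CSCC(=O)Nc1cc(Br)c(Br)c(Br)c1
F2 | step 1 | (±)-2-(methanesulfinyl)-N-(3,4,5-tribromophenyl)acetamide | CS(=O)CC(=O)Nc1cc(Br)c(Br)c(Br)c1
F3 | step 2 | 4,5,6-tribromo-3-(methylsulfanyl)-1H-indole | CSc1c[nH]c2cc(Br)c(Br)c(Br)c12
F4 | step 3 | bis[4,5,6-tribromo-3-(methylsulfanyl)-1H-indol-2-yl] disulfide | CSc1c(SSc2[nH]c3cc(Br)c(Br)c(Br)c3c2SC)[nH]c2cc(Br)c(Br)c(Br)c12
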